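Assumption: chromone numbering is used (O1, C2, C3, C4, C4a, C5–C8, C8a; ring B C1'–C6'); "prenyl" means 3-methylbut-2-en-1-yl and MOM means methoxymethyl. The target has no stereocentre, so the only stereochemical element in the route is the enol ether geometry of 19, 21–23 and 25.

## Analysis of the target

Isoangustone A is 5,7,3',4'-tetrahydroxy-6,5'-diprenylisoflavone. Ring A (C4a, C5–C8, C8a) is a phloroglucinol-type benzene with hydroxyls at C5 and C7 and a prenyl group at C6 between them; ring C (O1, C2, C3, C4) is the 4-pyranone; ring B is a catechol (C3'–OH, C4'–OH) with a prenyl group at C5', bound through C1' to C3. There is no stereocentre, axis or stereogenic alkene, so the whole problem is regiochemistry and functional-group tolerance. The hardest point is ring A: C6 and C8 differ only in which of the two oxygens ortho to the C4 carbonyl has become O1. Any route that closes ring C onto a ring A with two free or equally protected ortho oxygens therefore gives the 6-prenyl and 8-prenyl isoflavones together. Ring B is a 1,3,4,5-tetrasubstituted benzene with the prenyl group ortho to oxygen and meta to the ring junction, a pattern that electrophilic substitution of a catechol does not deliver. The sensitive groups are four phenols, three of them ortho to a prenyl group (acid closes chromans), and two trisubstituted alkenes that rule out hydrogenolysis, strong Lewis acids and electrophilic oxidants. The feature used here: the neighbouring ring-A carbons C4a and C8a carry the C4 carbonyl carbon and O1 of ring C, and C5 beside C4a carries oxygen. This is the substituent pair that an aryne C4a≡C8a takes up from a carboxylate, with the C5 oxygen deciding the orientation.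

## Retrosynthetic reasoning

**27 to 26.** The four phenols are unmasked last. MOM ethers are chosen because they survive organolithiums, fluoride, iridium and palladium catalysis and base, direct every ring metalation of the route, and leave under dilute protic acid that does not protonate a trisubstituted alkene at a useful rate.

**26 to 13 and 23 (key disconnection).** Three bonds of ring C are cut: O1–C8a, C4–C4a and O1–C2. Ring A becomes aryne 24, released from silyl triflate 13. C2, C3, C4, O1 and ring B come from the β-methoxyacrylic acid 23. The cut is made here because it moves the C6/C8 question out of phenol differentiation and into the polarisation of 24 by its C5 oxygen. The forward step has to add the carboxylate oxygen to C8a, shift the acyl group to C4a (ketone 25) and close ring C by addition–elimination at the methoxy-bearing carbon.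

**23 to 22 to 18 and 21.** The C3–C1' bond is cut between the acrylate α-carbon and ring B. The forward reaction is a Suzuki–Miyaura coupling of boronate 18 with the (Z)-iodide 21, with retention of alkene geometry, followed by ester hydrolysis. 21 comes from acrylate 19 through adduct 20.

**18 to 17 to 15 to 14.** The C1'–B bond is cut by a sterically controlled C–H borylation: in 17 only one ring C–H has no ortho substituent, and it is the one ring B needs. The C5'–prenyl bond is cut by ortho metalation of 15 (through 16), which places the prenyl group beside oxygen.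

**13 to 11 to 7 to 6.** The triflate is traced to a phenol (12) and the silyl group to a carbamate-directed ortho metalation (through 8, 9, 10). Phenol 6 is symmetric, so its two ortho positions are the same and only one silyl triflate can form.

**6 to 4 to 2 to 1.** The phenol oxygen of 6 is cut back to a C–H bond: borylation of 4 at its only unhindered position (boronate 5), then oxidation. The prenyl group is cut back to lithiation of 2 between its two MOM ethers (through 3). The prenyl group of C6 is thus fixed between the two future C5 and C7 oxygens before ring A meets ring C. Each of the six steps to 13 is controlled by symmetry or sterics and should give a single isomer.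

## Alternatives that were turned down

**Alternative 1:** the textbook route. Disconnection of C3–C1' by Suzuki–Miyaura coupling of 3-iodo-5,7-bis(methoxymethoxy)-6-prenylchromen-4-one A1 with boronate 18. A1 would come from acetophenone A2 (enaminone formation, iodocyclisation). Turned down because the key step only joins two finished ring systems. All regiochemistry falls on A2, whose single free hydroxyl must be the one remote from the prenyl group. In the triol precursor of A2 both ortho hydroxyls are hydrogen bonded to the ketone, and the more hindered one beside the prenyl group is the one more likely to stay unprotected. That hydroxyl leads to the 8-prenyl series, so A2 is the disfavoured isomer, and separations or extra protecting-group steps would be needed.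

**Alternative 2:** disconnection of C4–C4a and of C2 as a one-carbon unit. Friedel–Crafts or Houben–Hoesch acylation of a C-prenylphloroglucinol with a ring-B arylacetic acid derivative would give deoxybenzoin A3, followed by formylative ring closure. Turned down for two reasons. A3 has two free hydroxyls ortho to the ketone with no structural bias, so closure gives the target together with its 8-prenyl isomer A4. The acylation and closure reagents (ZnCl2/HCl, BF3·OEt2) are strong acids that meet two prenyl groups ortho to free phenols and would close chromans, while protecting the phenols deactivates the ring towards acylation.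

**Alternative 3:** disconnection of both aryl–prenyl bonds (C6–CH2 and C5'–CH2) by a late twofold aromatic Claisen rearrangement of the bis(1,1-dimethylallyl) ether A5 of the parent tetrahydroxyisoflavone. Turned down because ring B would behave (only C5' is free ortho to O4'), but the 7-O-allyl unit on ring A can migrate to C6 or C8. The less hindered C8 is expected to win, giving A4. A5 also requires selective etherification of O7 and O4' beside O5 and O3', and each tertiary allyl ether costs two steps. The key step would form two bonds without solving the regiochemical problem.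

Key step: step 13

## Route

Step 1
Reactants: 1 resorcinol
Product: 2 1,3-bis(methoxymethoxy)benzene
Conditions: NaH, DMF, 0 °C; MOMCl, 0 °C to rt
Reagents that add atoms: chloromethyl methyl ether, COCCl
Why: Twofold O-alkylation of the phenoxide (Williamson-type acetal formation); the MOM ethers serve as protecting groups and as directing groups for the later metalations.

Step 2
Reactants: 2 1,3-bis(methoxymethoxy)benzene
Product: 4 1,3-bis(methoxymethoxy)-2-(3-methylbut-2-en-1-yl)benzene, via 2-lithio-1,3-bis(methoxymethoxy)benzene 3 (not isolated)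
Conditions: n-BuLi, THF, 0 °C to rt; CuBr·SMe2 (10 mol %), prenyl bromide, −78 °C to rt
Reagents that add atoms: 1-bromo-3-methylbut-2-ene (prenyl bromide), CC(C)=CCBr
Why: Directed ortho metalation: C2, flanked by both MOM ethers, is by far the most acidic ring position; copper-catalysed SN2 allylation at the primary end of the allylic bromide should give the linear prenyl group.

Step 3
Reactants: 4 1,3-bis(methoxymethoxy)-2-(3-methylbut-2-en-1-yl)benzene
Product: 6 3,5-bis(methoxymethoxy)-4-(3-methylbut-2-en-1-yl)phenol, via aryl pinacol boronate 5 (not isolated)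
Conditions: [Ir(OMe)(cod)]2 (1.5 mol %), 4,4'-di-tert-butyl-2,2'-bipyridine (3 mol %), B2pin2, THF, 60 °C; then aq. NaOH, 30% H2O2, 0 °C
Reagents that add atoms: hydrogen peroxide, OO (the phenol oxygen); bis(pinacolato)diboron, CC1(C)OB(OC1(C)C)B1OC(C)(C)C(C)(C)O1 (boron of intermediate 5 only, lost again on oxidation)
Why: Iridium-catalysed aromatic C–H borylation is governed by sterics, and C5 of 4 is the only ring C–H without an ortho substituent, so 5 should form as one isomer; basic hydrogen peroxide then converts C–B into C–OH at the same carbon and does not epoxidise an unactivated alkene.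

Step 4
Reactants: 6 3,5-bis(methoxymethoxy)-4-(3-methylbut-2-en-1-yl)phenol
Product: 7 3,5-bis(methoxymethoxy)-4-(3-methylbut-2-en-1-yl)phenyl N-isopropylcarbamate
Conditions: i-PrNCO, Et3N (cat.), CH2Cl2, rt
Reagents that add atoms: isopropyl isocyanate, CC(C)N=C=O
Why: Base-catalysed addition of the phenol to the isocyanate; the N-monoalkyl carbamate is chosen because it directs ortho metalation after N-silylation and can later be removed by a mild E1cB cleavage.

Step 5
Reactants: 7 3,5-bis(methoxymethoxy)-4-(3-methylbut-2-en-1-yl)phenyl N-isopropylcarbamate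
Product: 11 3,5-bis(methoxymethoxy)-4-(3-methylbut-2-en-1-yl)-2-(trimethylsilyl)phenyl N-isopropylcarbamate, via N-silylated carbamate 8 (not isolated), via ortho-lithiated N-silylated carbamate 9 (not isolated), via C-silylated N-silylated carbamate 10 (not isolated)
Conditions: TBSOTf, TMEDA, Et2O, 0 °C to rt; TMEDA, n-BuLi, −78 °C; TMSCl, −78 °C to rt; cold aq. NaHSO4 work-up
Reagents that add atoms: chlorotrimethylsilane, C[Si](C)(C)Cl; tert-butyldimethylsilyl triflate, CC(C)(C)[Si](C)(C)OS(=O)(=O)C(F)(F)F (silicon on nitrogen in 8–10 only, removed on work-up)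
Why: N-silylation in the flask makes the tertiary carbamate 8, whose directed ortho metalation occurs at the ring C–H flanked by the carbamate and a MOM ether (two cooperating directing groups; both such positions are equivalent by symmetry); 9 is silylated on carbon and the labile N–Si bond is hydrolysed on work-up.

Step 6
Reactants: 11 3,5-bis(methoxymethoxy)-4-(3-methylbut-2-en-1-yl)-2-(trimethylsilyl)phenyl N-isopropylcarbamate
Product: 13 3,5-bis(methoxymethoxy)-4-(3-methylbut-2-en-1-yl)-2-(trimethylsilyl)phenyl trifluoromethanesulfonate, via ortho-silyl phenol 12 (not isolated)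
Conditions: DBU, Et2NH, MeCN, 40 °C; then PhNTf2, rt
Reagents that add atoms: N-phenylbis(trifluoromethanesulfonimide), O=S(=O)(N(c1ccccc1)S(=O)(=O)C(F)(F)F)C(F)(F)F
Why: DBU removes the carbamate N–H and the phenoxide leaves (E1cB), the isocyanate being trapped by Et2NH; the phenoxide of 12 is triflated in the same flask, all under basic conditions that spare the aryl–silicon bond, the MOM ethers and the alkene.

Step 7
Reactants: 14 catechol
Product: 15 1,2-bis(methoxymethoxy)benzene
Conditions: NaH, DMF, 0 °C; MOMCl, 0 °C to rt
Reagents that add atoms: chloromethyl methyl ether, COCCl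
Why: Twofold O-alkylation of the phenoxide, as in step 1.

Step 8
Reactants: 15 1,2-bis(methoxymethoxy)benzene
Product: 17 1,2-bis(methoxymethoxy)-3-(3-methylbut-2-en-1-yl)benzene, via 3-lithio-1,2-bis(methoxymethoxy)benzene 16 (not isolated)
Conditions: n-BuLi, TMEDA, THF, 0 °C; CuBr·SMe2 (10 mol %), prenyl bromide, −78 °C to rt
Reagents that add atoms: 1-bromo-3-methylbut-2-ene (prenyl bromide), CC(C)=CCBr
Why: Directed ortho metalation beside a MOM ether (C3 and C6 are equivalent), then copper-catalysed SN2 allylation as in step 2; this sets the prenyl group ortho to oxygen as ring B requires.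

Step 9
Reactants: 17 1,2-bis(methoxymethoxy)-3-(3-methylbut-2-en-1-yl)benzene
Product: 18 2-[3,4-bis(methoxymethoxy)-5-(3-methylbut-2-en-1-yl)phenyl]-4,4,5,5-tetramethyl-1,3,2-dioxaborolane
Conditions: [Ir(OMe)(cod)]2 (1.5 mol %), 4,4'-di-tert-butyl-2,2'-bipyridine (3 mol %), B2pin2, THF, 60 °C
Reagents that add atoms: bis(pinacolato)diboron, CC1(C)OB(OC1(C)C)B1OC(C)(C)C(C)(C)O1
Why: Sterically controlled iridium-catalysed C–H borylation: C5 is the only ring C–H of 17 without an ortho substituent (C4 lies beside prenyl, C6 beside a MOM ether), which puts boron meta to prenyl and para to the C2 oxygen.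

Step 10
Reactants: 19 methyl (E)-3-methoxyprop-2-enoate
Product: 21 methyl (Z)-2-iodo-3-methoxyprop-2-enoate, via iodo acetoxy adduct 20 (not isolated)
Conditions: NIS, AcOH, CH2Cl2, rt; then Et3N, rt
Reagents that add atoms: N-iodosuccinimide, O=C1CCC(=O)N1I; acetic acid, CC(=O)O (acetoxy group of intermediate 20 only, eliminated again)
Why: Electrophilic iodo-acetoxylation of the enol ether double bond, then amine-induced elimination of acetic acid; this addition–elimination sequence on β-alkoxyacrylates is expected to give the Z iodide (iodine cis to methoxy).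

Step 11
Reactants: 18 2-[3,4-bis(methoxymethoxy)-5-(3-methylbut-2-en-1-yl)phenyl]-4,4,5,5-tetramethyl-1,3,2-dioxaborolane; 21 methyl (Z)-2-iodo-3-methoxyprop-2-enoate
Product: 22 methyl (E)-2-[3,4-bis(methoxymethoxy)-5-(3-methylbut-2-en-1-yl)phenyl]-3-methoxyprop-2-enoate
Conditions: Pd(PPh3)4 (5 mol %), K3PO4, dioxane/H2O, 85 °C
Reagents that add atoms: none
Why: Suzuki–Miyaura coupling; oxidative addition of zerovalent palladium to the vinyl C–I bond and reductive elimination proceed with retention, so the aryl group ends cis to methoxy, which is the E β-methoxyacrylate.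

Step 12
Reactants: 22 methyl (E)-2-[3,4-bis(methoxymethoxy)-5-(3-methylbut-2-en-1-yl)phenyl]-3-methoxyprop-2-enoate
Product: 23 (E)-2-[3,4-bis(methoxymethoxy)-5-(3-methylbut-2-en-1-yl)phenyl]-3-methoxyprop-2-enoic acid
Conditions: LiOH·H2O, THF/MeOH/H2O, 40 °C; then 0.5 M HCl to pH 4, 0 °C
Reagents that add atoms: lithium hydroxide, [Li+].[OH-] (its oxygen becomes the carboxylic acid OH)
Why: Saponification of the methyl ester; once the carboxylate has formed the vinylogous carbonate is deactivated towards conjugate attack, and acidification only to pH 4 in the cold spares the MOM ethers and the enol ether.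

Step 13
Reactants: 13 3,5-bis(methoxymethoxy)-4-(3-methylbut-2-en-1-yl)-2-(trimethylsilyl)phenyl trifluoromethanesulfonate; 23 (E)-2-[3,4-bis(methoxymethoxy)-5-(3-methylbut-2-en-1-yl)phenyl]-3-methoxyprop-2-enoic acid
Product: 26 5,7-bis(methoxymethoxy)-3-[3,4-bis(methoxymethoxy)-5-(3-methylbut-2-en-1-yl)phenyl]-6-(3-methylbut-2-en-1-yl)-4H-chromen-4-one, via 3,5-bis(methoxymethoxy)-4-prenylbenzyne 24 (not isolated), via ortho-hydroxyaryl β-methoxy enone 25 (not isolated)
Conditions: CsF (4 equiv), THF, 125 °C, sealed tube (13 in slight excess)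
Reagents that add atoms: none
Why: Proposed new method: fluoride removes the silyl group of 13 and triflate leaves from the neighbouring carbon, giving aryne 24; the cesium carboxylate of 23 adds to C8a, the aryne carbon remote from the C5 MOM ether, because this places the aryl anion on C4a next to the inductively withdrawing oxygen, the general rule for 3-alkoxyarynes. The C4a anion then attacks the adjacent aryl ester carbonyl through a four-membered transition state, and the 1,3 acyl shift from oxygen to carbon gives the phenoxide of ketone 25. This part is the known insertion of arynes into the C–O bond of carboxylic acids, the closest known reaction type, which is documented to continue to 4-chromanones with acrylic acids and to flavones with arylpropiolic acids. New is the β-methoxyacrylic acid partner: the C8a phenoxide adds to the methoxy-bearing β-carbon of the enone in 25 (6-endo-trig oxa-Michael addition) and methoxide is expelled (E1cB), which closes ring C as the 4-pyranone. O1–C8a, C4–C4a and O1–C2 are thus formed, the two halves are joined and the C6 (not C8) position of the prenyl group is fixed in one operation, from precursors in which no phenol had to be told apart from another. No stereocentre is formed, and the E geometry of 23 is lost without consequence in the freely rotating enolate of the addition–elimination. The step needs the aryl anion to attack the ester carbonyl and not the β-carbon (which would close a 3-arylcoumarin); the s-cis conformation of the aryl ester, which holds the β-carbon away from C4a, should secure this. It also needs carboxylate addition to outrun an ene reaction of 24 with a prenyl alkene, which the anionic nucleophile and the slow release of the aryne by sparingly soluble CsF should secure.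

Step 14
Reactants: 26 5,7-bis(methoxymethoxy)-3-[3,4-bis(methoxymethoxy)-5-(3-methylbut-2-en-1-yl)phenyl]-6-(3-methylbut-2-en-1-yl)-4H-chromen-4-one
Product: 27 isoangustone A, 5,7-dihydroxy-3-[3,4-dihydroxy-5-(3-methylbut-2-en-1-yl)phenyl]-6-(3-methylbut-2-en-1-yl)-4H-chromen-4-one
Conditions: 3 M aq. HCl, MeOH, 45 °C
Reagents that add atoms: none
Why: Acid-catalysed transacetalisation of the four MOM ethers to methanol; acetal cleavage is far faster than protonation of a trisubstituted alkene in dilute acid at moderate temperature, so both prenyl groups should survive.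

## Compound list

1 | resorcinol (benzene-1,3-diol) | Oc1cccc(O)c1 | starting material
2 | 1,3-bis(methoxymethoxy)benzene | COCOc1cccc(OCOC)c1 | intermediate
3 | 2-lithio-1,3-bis(methoxymethoxy)benzene | [Li]c1c(OCOC)cccc1OCOC | intermediate
4 | 1,3-bis(methoxymethoxy)-2-(3-methylbut-2-en-1-yl)benzene | COCOc1cccc(OCOC)c1CC=C(C)C | intermediate
5 | 2-[3,5-bis(methoxymethoxy)-4-(3-methylbut-2-en-1-yl)phenyl]-4,4,5,5-tetramethyl-1,3,2-dioxaborolane | COCOc1cc(B2OC(C)(C)C(C)(C)O2)cc(OCOC)c1CC=C(C)C | intermediate
6 | 3,5-bis(methoxymethoxy)-4-(3-methylbut-2-en-1-yl)phenol | COCOc1cc(O)cc(OCOC)c1CC=C(C)C | intermediate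
7 | 3,5-bis(methoxymethoxy)-4-(3-methylbut-2-en-1-yl)phenyl N-isopropylcarbamate | COCOc1cc(OC(=O)NC(C)C)cc(OCOC)c1CC=C(C)C | intermediate
8 | 3,5-bis(methoxymethoxy)-4-(3-methylbut-2-en-1-yl)phenyl N-(tert-butyldimethylsilyl)-N-isopropylcarbamate | COCOc1cc(OC(=O)N(C(C)C)[Si](C)(C)C(C)(C)C)cc(OCOC)c1CC=C(C)C | intermediate
9 | 2-lithio-3,5-bis(methoxymethoxy)-4-(3-methylbut-2-en-1-yl)phenyl N-(tert-butyldimethylsilyl)-N-isopropylcarbamate | COCOc1cc(OC(=O)N(C(C)C)[Si](C)(C)C(C)(C)C)c([Li])c(OCOC)c1CC=C(C)C | intermediate
10 | 3,5-bis(methoxymethoxy)-4-(3-methylbut-2-en-1-yl)-2-(trimethylsilyl)phenyl N-(tert-butyldimethylsilyl)-N-isopropylcarbamate | COCOc1cc(OC(=O)N(C(C)C)[Si](C)(C)C(C)(C)C)c([Si](C)(C)C)c(OCOC)c1CC=C(C)C | intermediate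
11 | 3,5-bis(methoxymethoxy)-4-(3-methylbut-2-en-1-yl)-2-(trimethylsilyl)phenyl N-isopropylcarbamate | COCOc1cc(OC(=O)NC(C)C)c([Si](C)(C)C)c(OCOC)c1CC=C(C)C | intermediate
12 | 3,5-bis(methoxymethoxy)-4-(3-methylbut-2-en-1-yl)-2-(trimethylsilyl)phenol | COCOc1cc(O)c([Si](C)(C)C)c(OCOC)c1CC=C(C)C | intermediate
13 | 3,5-bis(methoxymethoxy)-4-(3-methylbut-2-en-1-yl)-2-(trimethylsilyl)phenyl trifluoromethanesulfonate | COCOc1cc(OS(=O)(=O)C(F)(F)F)c([Si](C)(C)C)c(OCOC)c1CC=C(C)C | intermediate
14 | catechol (benzene-1,2-diol) | Oc1ccccc1O | starting material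
15 | 1,2-bis(methoxymethoxy)benzene | COCOc1ccccc1OCOC | intermediate
16 | 3-lithio-1,2-bis(methoxymethoxy)benzene | [Li]c1cccc(OCOC)c1OCOC | intermediate
17 | 1,2-bis(methoxymethoxy)-3-(3-methylbut-2-en-1-yl)benzene | COCOc1cccc(CC=C(C)C)c1OCOC | intermediate
18 | 2-[3,4-bis(methoxymethoxy)-5-(3-methylbut-2-en-1-yl)phenyl]-4,4,5,5-tetramethyl-1,3,2-dioxaborolane | COCOc1cc(B2OC(C)(C)C(C)(C)O2)cc(CC=C(C)C)c1OCOC | intermediate
19 | methyl (E)-3-methoxyprop-2-enoate | CO/C=C/C(=O)OC | starting material
20 | methyl 3-acetoxy-2-iodo-3-methoxypropanoate (mixture of diastereomers, racemic) | COC(OC(C)=O)C(I)C(=O)OC | intermediate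
21 | methyl (Z)-2-iodo-3-methoxyprop-2-enoate | CO/C=C(\I)C(=O)OC | intermediate
22 | methyl (E)-2-[3,4-bis(methoxymethoxy)-5-(3-methylbut-2-en-1-yl)phenyl]-3-methoxyprop-2-enoate | CO/C=C(/C(=O)OC)c1cc(CC=C(C)C)c(OCOC)c(OCOC)c1 | intermediate
23 | (E)-2-[3,4-bis(methoxymethoxy)-5-(3-methylbut-2-en-1-yl)phenyl]-3-methoxyprop-2-enoic acid | CO/C=C(/C(=O)O)c1cc(CC=C(C)C)c(OCOC)c(OCOC)c1 | intermediate
24 | 3,5-bis(methoxymethoxy)-4-(3-methylbut-2-en-1-yl)benzyne (1,2-didehydrobenzene) | C1#CC=C(OCOC)C(CC=C(C)C)=C1OCOC | intermediate
25 | (E)-2-[3,4-bis(methoxymethoxy)-5-(3-methylbut-2-en-1-yl)phenyl]-1-[6-hydroxy-2,4-bis(methoxymethoxy)-3-(3-methylbut-2-en-1-yl)phenyl]-3-methoxyprop-2-en-1-one | CO/C=C(/C(=O)c1c(O)cc(OCOC)c(CC=C(C)C)c1OCOC)c1cc(CC=C(C)C)c(OCOC)c(OCOC)c1 | intermediate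
26 | 5,7-bis(methoxymethoxy)-3-[3,4-bis(methoxymethoxy)-5-(3-methylbut-2-en-1-yl)phenyl]-6-(3-methylbut-2-en-1-yl)-4H-chromen-4-one | CC(C)=CCc1cc(-c2coc3cc(OCOC)c(CC=C(C)C)c(OCOC)c3c2=O)cc(OCOC)c1OCOC | intermediate
27 | isoangustone A, 5,7-dihydroxy-3-[3,4-dihydroxy-5-(3-methylbut-2-en-1-yl)phenyl]-6-(3-methylbut-2-en-1-yl)-4H-chromen-4-one | CC(C)=CCc1cc(-c2coc3cc(O)c(CC=C(C)C)c(O)c3c2=O)cc(O)c1O | target

## Step count and risk

Total step count: 14. Longest linear sequence: 8 steps (steps 1–6, 13, 14); the ring-B branch (steps 7–12) is convergent with it.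

**Step 13 (key step, proposed new method).** Three processes could divert it:
- protonation of the C4a aryl anion by bifluoride before the acyl shift, which leaves an aryl ester and no C–C bond;
- conjugate attack of that anion on the β-carbon instead of the carbonyl (coumarin-type closure);
- ene reaction of the aryne with a prenyl alkene.

Fallback with known chemistry, from 18 and 13, returning at 26. Palladium-catalysed coupling of 18 with ethyl bromoacetate (Pd(OAc)2, P(o-tol)3, K3PO4, THF/H2O) would give ethyl 2-[3,4-bis(methoxymethoxy)-5-(3-methylbut-2-en-1-yl)phenyl]acetate F1. Saponification with LiOH would give 2-[3,4-bis(methoxymethoxy)-5-(3-methylbut-2-en-1-yl)phenyl]acetic acid F2. F2 and 13 with CsF in THF at 125 °C would give, by the established aryne insertion into the C–O bond of a simple carboxylic acid (again through 24), the 2-hydroxydeoxybenzoin 2-[3,4-bis(methoxymethoxy)-5-(3-methylbut-2-en-1-yl)phenyl]-1-[6-hydroxy-2,4-bis(methoxymethoxy)-3-(3-methylbut-2-en-1-yl)phenyl]ethan-1-one F3. Here the acid carries no electrophilic β-carbon, and the only phenol free to close ring C is the one the aryne delivered. Heating F3 with N,N-dimethylformamide dimethyl acetal would give the enaminone 2-[3,4-bis(methoxymethoxy)-5-(3-methylbut-2-en-1-yl)phenyl]-3-(dimethylamino)-1-[6-hydroxy-2,4-bis(methoxymethoxy)-3-(3-methylbut-2-en-1-yl)phenyl]prop-2-en-1-one F4, which closes with loss of dimethylamine to 26.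

**Step 3.** The iridium boryl catalyst and the pinacolborane formed could hydroborate, isomerise or borylate the prenyl alkene alongside the ring C–H.

Fallback from 2, returning at 6, with the oxygen introduced before the alkene. Borylation of 2 under the same conditions (C5 is its only unhindered C–H) would give 2-[3,5-bis(methoxymethoxy)phenyl]-4,4,5,5-tetramethyl-1,3,2-dioxaborolane F5, oxidised in the flask to 3,5-bis(methoxymethoxy)phenol F6. TIPSCl/imidazole would give [3,5-bis(methoxymethoxy)phenoxy]triisopropylsilane F7. The bulky silyl ether is a poor director and shields its own flanks, so n-BuLi should metalate between the two MOM ethers to 4-lithio-3,5-bis(methoxymethoxy)-1-(triisopropylsilyloxy)benzene F8. Copper-catalysed prenylation would give [3,5-bis(methoxymethoxy)-4-(3-methylbut-2-en-1-yl)phenoxy]triisopropylsilane F9, and Bu4NF would release 6.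

**Step 9.** The same alkene-side processes as in step 3 could occur, and in addition partial borylation beside the MOM ether.

Fallback from 15, returning at 22, with the prenyl group introduced last by cross-coupling. Lithiation of 15 to 16 as in step 8 and quenching with 1,2-dibromotetrafluoroethane would give 3-bromo-1,2-bis(methoxymethoxy)benzene F10. Iridium-catalysed borylation (no alkene present; C5 again the only unhindered C–H) would give 2-[3-bromo-4,5-bis(methoxymethoxy)phenyl]-4,4,5,5-tetramethyl-1,3,2-dioxaborolane F11. Suzuki–Miyaura coupling with 21 at moderate temperature, where the vinyl iodide reacts well ahead of the hindered electron-rich aryl bromide, would give methyl (E)-2-[3-bromo-4,5-bis(methoxymethoxy)phenyl]-3-methoxyprop-2-enoate F12. Stille coupling of F12 with tributyl(3-methylbut-2-en-1-yl)stannane (Pd(PPh3)4, DMF, 90 °C) would give 22.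

**Step 5.** Two processes could compete with ring metalation: deprotonation of the benzylic and allylic CH2 of the prenyl group flanked by two MOM ethers, and attack of n-BuLi on an incompletely N-silylated carbamate.

Fallback from 6, returning at 13, replacing steps 4–6 by a halogen–metal exchange and retro-Brook sequence. Iodination of the phenoxide (I2, NaHCO3, THF/H2O, 0 °C; both ortho positions equivalent, para position blocked) would give 2-iodo-3,5-bis(methoxymethoxy)-4-(3-methylbut-2-en-1-yl)phenol F13. Hexamethyldisilazane would give [2-iodo-3,5-bis(methoxymethoxy)-4-(3-methylbut-2-en-1-yl)phenoxy]trimethylsilane F14. n-BuLi at −78 °C would give by iodine–lithium exchange [2-lithio-3,5-bis(methoxymethoxy)-4-(3-methylbut-2-en-1-yl)phenoxy]trimethylsilane F15. A 1,3 shift of silicon from oxygen to carbon would turn F15 into the lithium salt of 12, and Tf2O would give 13.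

**Step 14.** Once the phenols are free, acid could close a chroman by adding a phenol to the neighbouring prenyl alkene, or add methanol across the alkene.

Fallback from 26, returning at 27, exchanging the protecting group under buffered aprotic conditions so that no free phenol meets acid. TESOTf with 2,2'-bipyridyl in CH2Cl2 converts aryl MOM ethers into aryl silyl ethers and would give 5,7-bis(triethylsilyloxy)-3-[3,4-bis(triethylsilyloxy)-5-(3-methylbut-2-en-1-yl)phenyl]-6-(3-methylbut-2-en-1-yl)-4H-chromen-4-one F16. KF in MeOH at rt would then give 27.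

## Further compounds

F1 | step 13 | ethyl 2-[3,4-bis(methoxymethoxy)-5-(3-methylbut-2-en-1-yl)phenyl]acetate | CCOC(=O)Cc1cc(CC=C(C)C)c(OCOC)c(OCOC)c1
F2 | step 13 | 2-[3,4-bis(methoxymethoxy)-5-(3-methylbut-2-en-1-yl)phenyl]acetic acid | OC(=O)Cc1cc(CC=C(C)C)c(OCOC)c(OCOC)c1
F3 | step 13 | 2-[3,4-bis(methoxymethoxy)-5-(3-methylbut-2-en-1-yl)phenyl]-1-[6-hydroxy-2,4-bis(methoxymethoxy)-3-(3-methylbut-2-en-1-yl)phenyl]ethan-1-one | O=C(Cc1cc(CC=C(C)C)c(OCOC)c(OCOC)c1)c1c(O)cc(OCOC)c(CC=C(C)C)c1OCOC
F4 | step 13 | 2-[3,4-bis(methoxymethoxy)-5-(3-methylbut-2-en-1-yl)phenyl]-3-(dimethylamino)-1-[6-hydroxy-2,4-bis(methoxymethoxy)-3-(3-methylbut-2-en-1-yl)phenyl]prop-2-en-1-one | CN(C)C=C(c1cc(CC=C(C)C)c(OCOC)c(OCOC)c1)C(=O)c1c(O)cc(OCOC)c(CC=C(C)C)c1OCOC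
F5 | step 3 | 2-[3,5-bis(methoxymethoxy)phenyl]-4,4,5,5-tetramethyl-1,3,2-dioxaborolane | COCOc1cc(B2OC(C)(C)C(C)(C)O2)cc(OCOC)c1
F6 | step 3 | 3,5-bis(methoxymethoxy)phenol | COCOc1cc(O)cc(OCOC)c1
F7 | step 3 | [3,5-bis(methoxymethoxy)phenoxy]triisopropylsilane | COCOc1cc(O[Si](C(C)C)(C(C)C)C(C)C)cc(OCOC)c1
F8 | step 3 | 4-lithio-3,5-bis(methoxymethoxy)-1-(triisopropylsilyloxy)benzene | [Li]c1c(OCOC)cc(O[Si](C(C)C)(C(C)C)C(C)C)cc1OCOC
F9 | step 3 | [3,5-bis(methoxymethoxy)-4-(3-methylbut-2-en-1-yl)phenoxy]triisopropylsilane | COCOc1cc(O[Si](C(C)C)(C(C)C)C(C)C)cc(OCOC)c1CC=C(C)C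
F10 | step 9 | 3-bromo-1,2-bis(methoxymethoxy)benzene | COCOc1cccc(Br)c1OCOC
F11 | step 9 | 2-[3-bromo-4,5-bis(methoxymethoxy)phenyl]-4,4,5,5-tetramethyl-1,3,2-dioxaborolane | COCOc1cc(B2OC(C)(C)C(C)(C)O2)cc(Br)c1OCOC
F12 | step 9 | methyl (E)-2-[3-bromo-4,5-bis(methoxymethoxy)phenyl]-3-methoxyprop-2-enoate | CO/C=C(/C(=O)OC)c1cc(Br)c(OCOC)c(OCOC)c1
F13 | step 5 | 2-iodo-3,5-bis(methoxymethoxy)-4-(3-methylbut-2-en-1-yl)phenol | COCOc1cc(O)c(I)c(OCOC)c1CC=C(C)C
F14 | step 5 | [2-iodo-3,5-bis(methoxymethoxy)-4-(3-methylbut-2-en-1-yl)phenoxy]trimethylsilane | COCOc1cc(O[Si](C)(C)C)c(I)c(OCOC)c1CC=C(C)C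
F15 | step 5 | [2-lithio-3,5-bis(methoxymethoxy)-4-(3-methylbut-2-en-1-yl)phenoxy]trimethylsilane | [Li]c1c(O[Si](C)(C)C)cc(OCOC)c(CC=C(C)C)c1OCOC
F16 | step 14 | 5,7-bis(triethylsilyloxy)-3-[3,4-bis(triethylsilyloxy)-5-(3-methylbut-2-en-1-yl)phenyl]-6-(3-methylbut-2-en-1-yl)-4H-chromen-4-one | CC[Si](CC)(CC)Oc1cc2occ(-c3cc(CC=C(C)C)c(O[Si](CC)(CC)CC)c(O[Si](CC)(CC)CC)c3)c(=O)c2c(O[Si](CC)(CC)CC)c1CC=C(C)C
A1 | alternative 1 | 3-iodo-5,7-bis(methoxymethoxy)-6-(3-methylbut-2-en-1-yl)-4H-chromen-4-one | COCOc1cc2occ(I)c(=O)c2c(OCOC)c1CC=C(C)C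
A2 | alternative 1 | 1-[6-hydroxy-2,4-bis(methoxymethoxy)-3-(3-methylbut-2-en-1-yl)phenyl]ethan-1-one | CC(=O)c1c(O)cc(OCOC)c(CC=C(C)C)c1OCOC
A3 | alternative 2 | 2-[3,4-dihydroxy-5-(3-methylbut-2-en-1-yl)phenyl]-1-[2,4,6-trihydroxy-3-(3-methylbut-2-en-1-yl)phenyl]ethan-1-one | CC(C)=CCc1cc(CC(=O)c2c(O)cc(O)c(CC=C(C)C)c2O)cc(O)c1O
A4 | alternative 2 | 5,7-dihydroxy-3-[3,4-dihydroxy-5-(3-methylbut-2-en-1-yl)phenyl]-8-(3-methylbut-2-en-1-yl)-4H-chromen-4-one | CC(C)=CCc1cc(-c2coc3c(CC=C(C)C)c(O)cc(O)c3c2=O)cc(O)c1O
A5 | alternative 3 | 5-hydroxy-3-{3-hydroxy-4-[(2-methylbut-3-en-2-yl)oxy]phenyl}-7-[(2-methylbut-3-en-2-yl)oxy]-4H-chromen-4-one | C=CC(C)(C)Oc1cc(O)c2c(c1)occ(-c1ccc(OC(C)(C)C=C)c(O)c1)c2=O
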